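Cuts, in retrosynthetic order: the ten O–CH3 bonds of a decamethyl ether; the ether bond between the oxygen on ring B C4 and ring C C3; the ring C–ring D biaryl bond; the ring A C3–C4 bond; the bond from the ring B C1 oxygen to ring A C1.
Feature used: ring A, the terminal 3,5-dihydroxyphenoxy ring (ether carbon C1, hydroxyls on C3 and C5), is a phloroglucinol mono-aryl ether, that is a folded 3,5-dioxohexanoyl chain. It maps atom for atom onto a 4-aryloxy-6-methyl-2-pyrone (pyrone C4 = ring A C1, lactone carbon C2 = C3, methyl carbon = C4, C6 = C5).
Forward: rings B, C and D are bought as arenes. The crowded ring B oxygen is bound to pyrone C4 by addition–elimination, then the pyrone is opened and closed again through its methyl carbon; this builds ring A, the only ring made in the route.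
The ring A–ring B unit is methylated, debenzylated and joined by Ullmann etherification to the mono-iodinated oxidative dimer of 1,3,5-trimethoxybenzene (rings C and D). All methyl ethers fall in the last step.
Stereochemistry: none has to be set. The target has no stereocentre, and the biaryl axis is not stereogenic because ring D carries two identical ortho hydroxyls.
Key step: step 5

Remark on the chemistry: since the target has no stereogenic unit, only the central double bond of the transient compound 8 carries a descriptor in its SMILES.

Step 1
Reactants: 1 4-hydroxy-6-methyl-2H-pyran-2-one (triacetic acid lactone)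
Product: 2 4-bromo-6-methyl-2H-pyran-2-one
Conditions: PBr3, DMF, 60 °C
Reagents that add atoms: phosphorus tribromide, BrP(Br)Br
Why: Vilsmeier-type activation of the vinylogous acid hydroxyl by PBr3/DMF followed by addition–elimination of bromide is the standard deoxybromination of 4-hydroxy-2-pyrones and leaves the lactone and the methyl group untouched.

Step 2
Reactants: 3 2,6-dimethoxy-1,4-benzoquinone
Product: 4 2,6-dimethoxybenzene-1,4-diol
Conditions: Na2S2O4, EtOAc/H2O, rt, argon
Reagents that add atoms: none
Why: Dithionite reduction of a benzoquinone to its hydroquinone is fast and clean in a two-phase system, and work under argon keeps the electron-rich diol from re-oxidising.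

Step 3
Reactants: 4 2,6-dimethoxybenzene-1,4-diol
Product: 5 4-(benzyloxy)-2,6-dimethoxyphenol
Conditions: BnBr (1.0 equiv), K2CO3, degassed DMF, 0 °C to rt, argon
Reagents that add atoms: benzyl bromide, BrCc1ccccc1
Why: Williamson ether synthesis with one equivalent of halide should pick the C4 hydroxyl, which is the more acidic one (meta to both methoxy groups) and sterically open, while the C1 hydroxyl is flanked and hydrogen-bonded by two methoxy groups.

Step 4
Reactants: 2 4-bromo-6-methyl-2H-pyran-2-one; 5 4-(benzyloxy)-2,6-dimethoxyphenol
Product: 6 4-[4-(benzyloxy)-2,6-dimethoxyphenoxy]-6-methyl-2H-pyran-2-one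
Conditions: K2CO3, DMF, 50 °C, argon
Reagents that add atoms: none
Why: Addition–elimination (vinylogous acyl substitution) of a phenoxide at C4 of a 4-halo-2-pyrone is a known reaction that accepts crowded phenoxides because the oxygen attacks an open sp2 carbon activated by the lactone carbonyl, and K2CO3 is too weak to deprotonate the C6 methyl group.

Step 5
Reactants: 6 4-[4-(benzyloxy)-2,6-dimethoxyphenoxy]-6-methyl-2H-pyran-2-one
Product: 9 5-[4-(benzyloxy)-2,6-dimethoxyphenoxy]benzene-1,3-diol, via lithium methylidenepyranolate 7 (not isolated), via lithium ketene enolate 8 (not isolated)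
Conditions: LiN(SiMe3)2 (3 equiv), THF (0.02 M), 6 added to the base at –78 °C, then 60 °C; 1 M HCl, 0 °C
Reagents that add atoms: none
Why: Proposed new method: LiN(SiMe3)2 removes a proton from the C6 methyl group of 6 to give the cross-conjugated trienolate 7, whose lactone C2–O1 bond should break on warming by E1cB loss of the ring oxygen as an enolate, as the enolates of aryl and enol esters do, which unmasks the ketene enolate 8, the triketide chain in its most reactive acyl form. Rotation about the former C5–C6 bond puts the enolate CH2 carbon in place of the oxygen next to the ketene carbon; C–C bond formation (ring A C3–C4) and deprotonation of the dienone by a second equivalent of base give the resorcinol dianion as an irreversible sink, whereas closure through oxygen only returns 7. Ring A closes in a 6-(enolendo)-exo-dig mode at the ketene carbon, which can also be read as the 6π electrocyclisation of a dienylketene, and the cis placement of the two chain ends on the central double bond that this needs is inherited from the pyrone ring. The closest known reaction types are the hot-alkoxide recyclisation of 4-methoxy-6-methyl-2-pyrone to 5-methoxyresorcinol, the Mg(OMe)2-induced Claisen refolding of pyranopyrandiones to acylphloroglucinols and the methoxide rearrangement of ylidenebutenolides to cyclopentene-1,3-diones, none of which has been shown with a 4-aryloxy group or with an amide base. The selectivity needed is acylation of the methyl carbon without loss of the ring B aryloxide from the vinylogous ester carbon (pyrone C4), and it is secured by excluding every oxygen nucleophile, since methoxide or hydroxide would expel the better leaving aryloxide by addition–elimination well before the slow methyl ketone Claisen step, by adding 6 to excess base so that no neutral pyrone is left for 7 to attack, and by high dilution. No stereocentre is formed.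

Step 6
Reactants: 9 5-[4-(benzyloxy)-2,6-dimethoxyphenoxy]benzene-1,3-diol
Product: 10 5-(benzyloxy)-2-(3,5-dimethoxyphenoxy)-1,3-dimethoxybenzene
Conditions: Me2SO4, K2CO3, acetone, reflux
Reagents that add atoms: dimethyl sulfate, COS(=O)(=O)OC
Why: Williamson O-methylation with the hard electrophile dimethyl sulfate and K2CO3 in acetone favours O- over C-alkylation of the phloroglucinol-type ring and touches neither the benzyl ether nor the diaryl ether.

Step 7
Reactants: 10 5-(benzyloxy)-2-(3,5-dimethoxyphenoxy)-1,3-dimethoxybenzene
Product: 11 4-(3,5-dimethoxyphenoxy)-3,5-dimethoxyphenol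
Conditions: H2 (1 atm), 10% Pd/C, EtOAc/MeOH, rt
Reagents that add atoms: none
Why: Catalytic hydrogenolysis cleaves only the benzylic C–O bond, since aryl methyl ethers and the diaryl ether are inert to H2 over Pd/C at ambient pressure.

Step 8
Reactants: 12 1,3,5-trimethoxybenzene (two molecules)
Product: 13 2,2',4,4',6,6'-hexamethoxy-1,1'-biphenyl
Conditions: anhydrous FeCl3 (1.0 equiv per arene), CH2Cl2, 0 °C to rt; MeOH quench
Reagents that add atoms: none
Why: Scholl-type oxidative dehydrodimerisation through the arene radical cation can give only one biaryl because the three free positions of 12 are equivalent, and the twisted tetra-ortho-substituted product is no easier to oxidise than 12, so limiting FeCl3 should hold back oligomers and ring chlorination.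

Step 9
Reactants: 13 2,2',4,4',6,6'-hexamethoxy-1,1'-biphenyl
Product: 14 3-iodo-2,2',4,4',6,6'-hexamethoxy-1,1'-biphenyl
Conditions: NIS (0.9 equiv), MeCN, 0 °C, dark
Reagents that add atoms: N-iodosuccinimide, O=C1CCC(=O)N1I
Why: Electrophilic aromatic iodination of a phloroglucinol trimethyl ether ring needs no acid, the four free positions of 13 are equivalent, and a slight deficit of NIS at low temperature should keep iodination of the second ring low, with unreacted 13 returned to the step.

Step 10
Reactants: 11 4-(3,5-dimethoxyphenoxy)-3,5-dimethoxyphenol; 14 3-iodo-2,2',4,4',6,6'-hexamethoxy-1,1'-biphenyl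
Product: 15 3-[4-(3,5-dimethoxyphenoxy)-3,5-dimethoxyphenoxy]-2,2',4,4',6,6'-hexamethoxy-1,1'-biphenyl
Conditions: CuI (20 mol%), picolinic acid (40 mol%), K3PO4, DMSO, 100 °C, argon
Reagents that add atoms: none
Why: Ligand-accelerated Ullmann ether synthesis (CuI/picolinic acid), a system devised for ortho-substituted partners, pairs the crowded iodide with the sterically free and nucleophilic phenoxide of 11.

Step 11
Reactants: 15 3-[4-(3,5-dimethoxyphenoxy)-3,5-dimethoxyphenoxy]-2,2',4,4',6,6'-hexamethoxy-1,1'-biphenyl
Product: 16 3-[4-(3,5-dihydroxyphenoxy)-3,5-dihydroxyphenoxy]-[1,1'-biphenyl]-2,2',4,4',6,6'-hexol (CNP0248644.0)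
Conditions: BBr3 (excess), CH2Cl2, –78 °C to rt; ice/H2O, argon
Reagents that add atoms: none
Why: Lewis acid dealkylation of aryl methyl ethers with BBr3 (borate formation, then SN2 attack of bromide on methyl) cleaves alkyl–oxygen bonds only, so both diaryl ether bonds and the biaryl bond stay, and cold aqueous hydrolysis under argon should free the decaphenol.

Compound list
1 | 4-hydroxy-6-methyl-2H-pyran-2-one | Cc1cc(O)cc(=O)o1 | starting material
2 | 4-bromo-6-methyl-2H-pyran-2-one | Cc1cc(Br)cc(=O)o1 | intermediate
3 | 2,6-dimethoxy-1,4-benzoquinone | COC1=CC(=O)C=C(OC)C1=O | starting material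
4 | 2,6-dimethoxybenzene-1,4-diol | COc1cc(O)cc(OC)c1O | intermediate
5 | 4-(benzyloxy)-2,6-dimethoxyphenol | COc1cc(OCc2ccccc2)cc(OC)c1O | intermediate
6 | 4-[4-(benzyloxy)-2,6-dimethoxyphenoxy]-6-methyl-2H-pyran-2-one | Cc1cc(Oc2c(OC)cc(OCc3ccccc3)cc2OC)cc(=O)o1 | intermediate
7 | lithium 4-[4-(benzyloxy)-2,6-dimethoxyphenoxy]-6-methylidene-6H-pyran-2-olate | [Li+].C=C1C=C(Oc2c(OC)cc(OCc3ccccc3)cc2OC)C=C([O-])O1 | intermediate
8 | lithium (3E)-4-[4-(benzyloxy)-2,6-dimethoxyphenoxy]-6-oxohexa-1,3,5-trien-2-olate (chain ends cis on the central double bond) | [Li+].C=C([O-])/C=C(\C=C=O)Oc1c(OC)cc(OCc2ccccc2)cc1OC | intermediate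
9 | 5-[4-(benzyloxy)-2,6-dimethoxyphenoxy]benzene-1,3-diol | Oc1cc(O)cc(Oc2c(OC)cc(OCc3ccccc3)cc2OC)c1 | intermediate
10 | 5-(benzyloxy)-2-(3,5-dimethoxyphenoxy)-1,3-dimethoxybenzene | COc1cc(OC)cc(Oc2c(OC)cc(OCc3ccccc3)cc2OC)c1 | intermediate
11 | 4-(3,5-dimethoxyphenoxy)-3,5-dimethoxyphenol | COc1cc(OC)cc(Oc2c(OC)cc(O)cc2OC)c1 | intermediate
12 | 1,3,5-trimethoxybenzene | COc1cc(OC)cc(OC)c1 | starting material
13 | 2,2',4,4',6,6'-hexamethoxy-1,1'-biphenyl | COc1cc(OC)c(-c2c(OC)cc(OC)cc2OC)c(OC)c1 | intermediate
14 | 3-iodo-2,2',4,4',6,6'-hexamethoxy-1,1'-biphenyl | COc1cc(OC)c(-c2c(OC)cc(OC)c(I)c2OC)c(OC)c1 | intermediate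
15 | 3-[4-(3,5-dimethoxyphenoxy)-3,5-dimethoxyphenoxy]-2,2',4,4',6,6'-hexamethoxy-1,1'-biphenyl | COc1cc(OC)cc(Oc2c(OC)cc(Oc3c(OC)cc(OC)c(-c4c(OC)cc(OC)cc4OC)c3OC)cc2OC)c1 | intermediate
16 | 3-[4-(3,5-dihydroxyphenoxy)-3,5-dihydroxyphenoxy]-[1,1'-biphenyl]-2,2',4,4',6,6'-hexol | Oc1cc(O)cc(Oc2c(O)cc(Oc3c(O)cc(O)c(-c4c(O)cc(O)cc4O)c3O)cc2O)c1 | target

Total step count: 11. Longest linear sequence: 8 steps (3 → 4 → 5 → 6 → 9 → 10 → 11 → 15 → 16). Step 1 and steps 8–9 are side branches.

Steps most likely to fail

Step 5 (the proposed new method).
- **What may go wrong:** The trienolate may resist ring opening at the temperatures it survives. It may be consumed by intermolecular C-acylation or by attack on pyrone C4 of another molecule with loss of the aryloxide. The ketene may be intercepted by the amide base.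
- **Fallback (known chemistry):** It sets out from phenol 5 and comes back to the route at 10, so that steps 4 to 6 are bypassed.
  - Phenol 5 is coupled with commercial 1-iodo-3,5-dimethoxybenzene in a ligand-accelerated Ullmann ether synthesis (CuI, picolinic acid, K3PO4, DMSO, 100 °C).
  - The hindered partner is then the phenoxide and the iodide is open, the combination for which these conditions are established.
  - Ring A is bought instead of built, and no compound outside the list is made (entry F0).

Step 10.
- **What may go wrong:** Insertion of copper into an iodide flanked by two methoxy groups on a very electron-rich ring may be slow. Protodeiodination of 14 and oxidative decay of the phenoxide of 11 could then take over.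
- **Fallback:** It reverses the roles of the two partners and changes the metal. It sets out from 14 and 11 and comes back at 15.
  - Iodine–lithium exchange on 14 (n-BuLi, THF, –78 °C) and quench with B(OMe)3 give dimethyl (2,2',4,4',6,6'-hexamethoxybiphenyl-3-yl)boronate F1.
  - F1 is oxidised in the same flask (H2O2, NaOH) to 2,2',4,4',6,6'-hexamethoxybiphenyl-3-ol F2.
  - Phenol 11 is converted with Tf2O and pyridine in CH2Cl2 into 4-(3,5-dimethoxyphenoxy)-3,5-dimethoxyphenyl trifluoromethanesulfonate F3.
  - A Buchwald–Hartwig-type C–O coupling of F2 with F3 (Pd(OAc)2, tBuXPhos, K3PO4, toluene, 100 °C) should give 15. The metal now inserts at an unhindered carbon and the crowded ring enters as the phenoxide.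

Step 11.
- **What may go wrong:** Cleavage of the ten methyl ethers may stop short. The free polyphenol may be lost to air oxidation, or to acid-promoted hydrolysis of the ring A ether, during aqueous isolation and chromatography.
- **Fallback:** It sets out from 15 and comes back at 16, replacing direct isolation by capture, purification and mild release.
  - After the BBr3 treatment the crude phenol is not purified but peracetylated (Ac2O, pyridine) to 3-[4-(3,5-diacetoxyphenoxy)-3,5-diacetoxyphenoxy]biphenyl-2,2',4,4',6,6'-hexayl hexaacetate F4.
  - F4 is stable on silica gel and can be separated from partly methylated material, which is returned to the demethylation.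
  - Zemplén deacetylation (catalytic NaOMe, degassed MeOH, argon, neutralisation with acidic resin) then releases 16 without strong acid or oxidant.

Further compounds
F0 | step 5 | none | none
F1 | step 10 | dimethyl (2,2',4,4',6,6'-hexamethoxybiphenyl-3-yl)boronate | COB(OC)c1c(OC)cc(OC)c(-c2c(OC)cc(OC)cc2OC)c1OC
F2 | step 10 | 2,2',4,4',6,6'-hexamethoxybiphenyl-3-ol | COc1cc(OC)c(-c2c(OC)cc(OC)cc2OC)c(OC)c1O
F3 | step 10 | 4-(3,5-dimethoxyphenoxy)-3,5-dimethoxyphenyl trifluoromethanesulfonate | COc1cc(OC)cc(Oc2c(OC)cc(OS(=O)(=O)C(F)(F)F)cc2OC)c1
F4 | step 11 | 3-[4-(3,5-diacetoxyphenoxy)-3,5-diacetoxyphenoxy]biphenyl-2,2',4,4',6,6'-hexayl hexaacetate | CC(=O)Oc1cc(OC(C)=O)cc(Oc2c(OC(C)=O)cc(Oc3c(OC(C)=O)cc(OC(C)=O)c(-c4c(OC(C)=O)cc(OC(C)=O)cc4OC(C)=O)c3OC(C)=O)cc2OC(C)=O)c1
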